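## Structural features

The target is (2S)-4'-O-geranylnaringenin: ring A, a phloroglucinol-type benzene ring with free hydroxyls at C5 and C7, is fused through C4a and C8a to the dihydropyranone ring C, whose C2 carries the para-oxygenated ring B. The oxygen of ring B is etherified with a (2E)-3,7-dimethylocta-2,6-dienyl (geranyl) chain that holds two trisubstituted alkenes and an allylic aryl ether, which rules out hydrogenolysis, strong Lewis acids and long exposure to strong protic acid. C2 is the only stereocentre, so no second stereocentre stands next to it; it is benzylic, bonded to the ring oxygen O1 and β to the C4 ketone, so any base that enolises C3 can open ring C by E1cB elimination to the 2'-hydroxychalcone and erase the configuration. The two phenols of ring A must be masked whenever carbanions or arynes are present. The carbon skeleton is simple, and the real difficulty is to close ring C on the electron-rich ring A in enantiopure form, without a chalcone on the way and without leaving the finished β-aryloxy ketone in a basic medium. The key step exploits the fact that O1 and the C4 carbonyl stand on the adjacent ring A carbons C8a and C4a, with the C5 oxygen next to C4a: this is the pattern in which a nucleophile and an electrophile add across a 3-alkoxybenzyne, the nucleophile entering meta to the alkoxy group. The other four ring atoms O1–C2–C3–C4 then come from a 3-aryl-3-oxypropanoate in which C2 is already set and its C–O bond is never broken.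

## Logic of the disconnections

**16 from 15.** The two acetal O–CH2 bonds at O5 and O7 are cut. Ring A cannot travel as a free phenol, because a phenoxide adds to an aryne and a phenol protonates an aryl anion, whereas formaldehyde acetals survive organolithium reagents, fluoride and alkoxide alike. Nothing is gained in skeleton, only freedom for the earlier steps. The forward step needs acid mild enough for the allylic aryl ether and the alkenes; the O5 acetal is activated by the peri carbonyl and the O7 acetal is the slow one.

**15 from 13 and 14.** O1–C8a and C4–C4a are cut together. Ring C falls apart into a two-carbon unit of ring A with free valences on neighbouring carbons (14) and the chain O1–C2–C3–C4 with C2 already in place (13). The gain is large: one step forms two bonds and a ring, no chalcone appears, and the C2–O bond is untouched. The forward step must put oxygen on C8a and not on C4a, must acylate faster than the C4a anion finds a proton, and must keep retro-aldol cleavage and ring opening of 15 away.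

**13 from 6, and 14 from 12.** Neither reacting partner is storable, so the O–Si bond of 13 and the strained triple bond of 14 are traced to 6 and 12. The free hydroxyl of 6 is deliberately not used as such: a fluoride salt cannot deprotonate an aliphatic alcohol cleanly, and a neutral alcohol adding to 14 would hand its own proton to C4a and stop at the uncyclised aryl ether. In 13, fluoride releases the alkoxide with no O–H proton in the flask, and the silyl group is also the sink for the methoxide lost from C4, which leaves as a neutral silyl methyl ether instead of staying as a base that would enolise 15. In 12 the silyl group must stand between the triflate and an acetal oxygen, so that the triple bond forms between the future C8a and C4a; the substitution pattern of 12 meets this. The (3S) descriptor of 6 corresponds to (2S) in 16, because the priority order O > aryl > CH2 is the same in both.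

**6 from 5.** The C–H bond at the carbinol carbon is cut, that is, the alcohol is traced to a ketone. This reduces the only stereocentre to a catalyst-controlled hydride transfer of known facial sense. The forward step must leave the alkenes and the ester alone and must work on an electron-rich aryl ketone.

**5 from 3 and 4.** The bond between the methylene carbon and the ester carbon (C3–C4 of the target) is cut. 4 cannot enolise, so the crossed Claisen condensation has a single direction. The forward step needs excess base to hold the product as its enolate.

**3 from 1 and 2.** The O–CH2 bond of the geranyl ether is cut. Both pieces are commercial, and 1 gives a soft, unhindered oxygen nucleophile. The forward step must alkylate at oxygen and at the primary allylic carbon without allylic transposition.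

**12 from 9 (through 10 and 11).** The C–Si bond and the O–S bond are cut. The bromine of 9 marks the carbon that receives silicon, and the phenolic oxygen first carries the silyl group and later the triflyl group. The forward sequence needs bromine–lithium exchange to outrun acetal-directed deprotonation, and a triflating agent that does not attack the acetals.

**9 from 8.** The C–Br bond is cut. The forward step must brominate ortho to the free hydroxyl and not at the position between the two acetal groups, and must stop at one bromine.

**8 from 7.** Two O–CH2 acetal bonds are cut. 7 is symmetrical, so the only issue in the forward step is the statistical distribution between mono-, bis- and tris-ether.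

## Other disconnections considered

Alternative 1: The cut runs through C3–C4 and O1–C2, so that ring C would be assembled from an acyl unit on ring A and the two vinyl carbons of a ring B styrene.
- *Forward key step.* Irradiation of 5,7-bis(tert-butyldimethylsilyloxy)-2,2-dimethyl-4H-1,3-benzodioxin-4-one A1 would release the quinoketene 3,5-bis(tert-butyldimethylsilyloxy)-6-(oxomethylidene)cyclohexa-2,4-dien-1-one A2. The ketene carbon and the ring carbonyl oxygen of A2 would add across the vinyl group of 4-(geranyloxy)styrene A3 in a hetero-Diels–Alder sense. The adduct is 5,7-bis(tert-butyldimethylsilyloxy)-4'-O-geranylflavanone, of which the (2S) enantiomer A4 is the one wanted.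
- *In its favour.* The polarity is matched: the terminal vinyl carbon of A3 goes to the ketene carbon and the benzylic carbon to oxygen. The medium is neutral, so no chalcone equilibrium threatens ring C while it forms. A1 and A3 are each about two steps from commercial phenols. The silyl ethers of A4 fall to buffered fluoride, which is kinder to the geranyl ether than acid.
- *Against it here.* C2 is created in the cycloaddition from two achiral partners, and no catalyst is known that controls a short-lived photogenerated ketene of this kind, so the step offers no handle for the (2S) configuration. Ketenes also tend to add to alkenes across their C=C bond to give four-membered ketones. A3 and A4 both absorb in the ultraviolet, and A2 is scavenged by traces of moisture.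
- *Comparison.* In step economy the alternative is the better (roughly six steps against eight). It is the equal of the chosen plan in forming two ring C bonds in one operation, and it is more convergent because the stereocentre arises in the same step. That is also where it fails the target: it would end in a racemate that needs resolution, whereas the chosen plan brings C2 in from a catalytic reduction and never breaks its C–O bond.

Alternative 2: Here ring A is cut, not ring C. C8–C8a, C5–C6, C7–C8 and C4a–C5 are disconnected, leaving an enantiopure 2-aryl-2,3-dihydropyran-4-one as carrier of C2.
- *Forward key step.* Photolysis of (2S)-6-(diazoacetyl)-2-[4-(geranyloxy)phenyl]-2,3-dihydro-4H-pyran-4-one A5 would trigger a Wolff rearrangement to the vinylketene (2S)-2-[4-(geranyloxy)phenyl]-6-(2-oxoethenyl)-2,3-dihydro-4H-pyran-4-one A6. A6 would add (triisopropylsilyloxy)ethyne A7 in a [2+2] sense. Four-electron ring opening of the four-membered adduct, six-electron electrocyclisation and tautomerisation would then give (2S)-5-hydroxy-7-(triisopropylsilyloxy)-4'-O-geranylflavanone A8.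
- *In its favour.* The benzannulation is an established reaction type (the photochemical Danheiser benzannulation), which is an advantage over the unprecedented aryne step. Ring C and its stereocentre would be made first by a catalytic asymmetric hetero-Diels–Alder reaction and would then meet only neutral conditions, so C2 is safer than in the chosen plan. The placement of the two ring A oxygens follows from the polarity of A7. The last step, fluoride desilylation of A8, is milder for the geranyl group than acid.
- *Against it here.* A5 is a cross-conjugated acyl dihydropyranone that needs a long sequence of its own. Diazoketones are hazardous and A7 is moisture-sensitive. The carbene from A5 and the ketene A6 can be intercepted by the two geranyl alkenes, and the enone chromophore of ring C is itself photoactive. The alkene that takes part in the electrocyclisation is a β-alkoxy enone, outside the usual range of the reaction.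
- *Comparison.* The alternative is better in precedent for the key step, in the security of C2 and in the final deprotection. It is equal in that the stereocentre is set by asymmetric catalysis before the key step. It is worse in step economy (well over ten steps against eight) and in operational safety, and it spends its most elaborate chemistry on ring A, the symmetrical part that 7 supplies ready-made.

Alternative 3: Only O1–C8a is cut, with C4 at the alcohol oxidation level.
- *Forward key step.* (1R,3S)-1-[2-Bromo-4,6-bis(methoxymethoxy)phenyl]-3-[4-(geranyloxy)phenyl]propane-1,3-diol A9, obtained by an asymmetric aldol and a carbonyl reduction, would be cyclised by an Ullmann-type etherification with CuI, 1,10-phenanthroline and Cs2CO3 in hot toluene. This would give (2S,4R)-5,7-bis(methoxymethoxy)-4'-O-geranylflavan-4-ol A10. Oxidation of the C4 alcohol of A10 would give 15, from which the route is the same.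
- *In its favour.* Every step is of an established type, so the key step carries less risk than the aryne annulation. No carbonyl is present when base is used, so neither retro-aldol cleavage nor ring opening can touch C2. The choice between the two hydroxyls is automatic, since only the C3 hydroxyl of A9 (the later O1) can reach the brominated carbon in a six-membered ring.
- *Against it here.* The aryl bromide of A9 is electron-rich and flanked on both sides, and the nucleophile is a secondary benzylic alkoxide. Such couplings need high temperature, where copper alkoxides are prone to β-hydride loss and the bromide to reduction. C4 is first reduced and then re-oxidised, so the C4 configuration of A10 is created only to be destroyed. The ring A ketone needed for the aldol is itself several steps from 7.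
- *Comparison.* The alternative is better in precedent and in protecting C2 against base. It is equal in protecting groups and final deprotection, since both plans pass through 15. It is worse in step and redox economy (about ten steps, two of them corrective redox steps), and its key step forms one ring bond where the chosen plan forms two.

Key step: step 7

Assumption: geranyl denotes (2E)-3,7-dimethylocta-2,6-dien-1-yl throughout, and a sequence run in one flask without isolation (steps 6 and 7) is counted as one step.

## Route

Step 1
Reactants: 1 4-hydroxyacetophenone; 2 geranyl bromide [(2E)-1-bromo-3,7-dimethylocta-2,6-diene]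
Product: 3 1-[4-(geranyloxy)phenyl]ethanone
Conditions: K2CO3, acetone, reflux
Reagents that add atoms: none
Why: Williamson ether synthesis: the phenoxide is alkylated at oxygen by SN2 displacement at the primary allylic bromide, which leaves the (2E) geometry untouched; K2CO3 does not deprotonate the methyl ketone.

Step 2
Reactants: 3 1-[4-(geranyloxy)phenyl]ethanone; 4 dimethyl carbonate
Product: 5 methyl 3-[4-(geranyloxy)phenyl]-3-oxopropanoate
Conditions: NaH (2.5 equiv), THF, reflux; AcOH
Reagents that add atoms: none
Why: Crossed Claisen condensation of the methyl ketone enolate with a carbonate that cannot enolise; the β-keto ester is drained from the equilibrium as its sodium enolate and set free by the acetic acid quench. The aryl geranyl ether offers NaH no point of attack.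

Step 3
Reactants: 5 methyl 3-[4-(geranyloxy)phenyl]-3-oxopropanoate
Product: 6 methyl (3S)-3-hydroxy-3-[4-(geranyloxy)phenyl]propanoate
Conditions: RuCl[(S,S)-TsDPEN](p-cymene) (1 mol%), HCO2H/Et3N 5:2, DMF, 40 °C
Reagents that add atoms: none
Why: Noyori–Ikariya asymmetric transfer hydrogenation: the Ru–H/N–H pair of the divalent ruthenium catalyst delivers hydride and proton to the ketone in a six-membered transition state in which the substrate aryl group lies against the η6-arene, and with the (S,S)-ligand this should give the (S)-aryl carbinol as it does for acetophenone (same priority order O > aryl > CH2). The trisubstituted alkenes and the ester are not reduced by this bifunctional hydride; the configuration of 6 is to be confirmed by Mosher ester analysis.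

Step 4
Reactants: 7 phloroglucinol (benzene-1,3,5-triol, dried)
Product: 8 3,5-bis(methoxymethoxy)phenol
Conditions: MOMCl (2.0 equiv), i-Pr2NEt, DMF, 0 to 20 °C
Reagents that add atoms: chloromethyl methyl ether, COCCl
Why: O-alkylation of the phenol with a chloromethyl ether; the three equivalent hydroxyls react statistically, so with two equivalents 8 should be the main component, to be separated by chromatography from the mono-ether (which can be resubmitted) and the tris-ether.

Step 5
Reactants: 8 3,5-bis(methoxymethoxy)phenol
Product: 9 2-bromo-3,5-bis(methoxymethoxy)phenol
Conditions: NBS (1.0 equiv), i-Pr2NH (10 mol%), CH2Cl2, −78 to 0 °C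
Reagents that add atoms: N-bromosuccinimide, O=C1CCC(=O)N1Br
Why: Electrophilic aromatic bromination of a highly activated phenol; with NBS and a catalytic secondary amine in a non-polar solvent the bromine is delivered from an N-bromoamine hydrogen-bonded to the phenolic O–H, which should direct it ortho to the hydroxyl and away from the para position, which is also crowded by the two flanking acetal groups. One equivalent at low temperature limits a second bromination, and no HBr is formed that could cleave the acetals.

Step 6
Reactants: 9 2-bromo-3,5-bis(methoxymethoxy)phenol
Product: 12 3,5-bis(methoxymethoxy)-2-(trimethylsilyl)phenyl trifluoromethanesulfonate, via aryl silyl ether 10 (not isolated), via lithium silylphenoxide 11 (not isolated)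
Conditions: (Me3Si)2NH, THF, 65 °C, then evaporation; n-BuLi, THF, −78 °C; PhNTf2, −78 to 20 °C
Reagents that add atoms: hexamethyldisilazane, C[Si](C)(C)N[Si](C)(C)C; N-phenylbis(trifluoromethanesulfonimide), O=S(=O)(N(c1ccccc1)S(=O)(=O)C(F)(F)F)C(F)(F)F
Why: O-silylation, bromine–lithium exchange and retro-Brook rearrangement: the aryllithium formed next to the silyloxy group takes the silyl group from oxygen in a 1,3 O-to-C shift driven by the change from aryl anion to phenoxide, and phenoxide 11 is then triflated on oxygen. Exchange at −78 °C is much faster than acetal-directed ring deprotonation, and the sulfonimide is used instead of triflic anhydride because it does not activate the acetals.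

Step 7
Reactants: 6 methyl (3S)-3-hydroxy-3-[4-(geranyloxy)phenyl]propanoate (1.2 equiv); 12 3,5-bis(methoxymethoxy)-2-(trimethylsilyl)phenyl trifluoromethanesulfonate (1.0 equiv)
Product: 15 (2S)-5,7-bis(methoxymethoxy)-4'-O-geranylflavanone, via trimethylsilyl ether 13 (not isolated), via 3,5-bis(methoxymethoxy)benzyne 14 (not isolated)
Conditions: Me3SiNMe2, THF, 20 °C, then evaporation; 12, CsF (1.5 equiv), 18-crown-6 (1.5 equiv), THF, 0 to 20 °C; pH 7 buffer (NaH2PO4/Na2HPO4), 0 °C
Reagents that add atoms: none
Why: Proposed new method: a fluoride-triggered formal [4+2] annulation of a 3-alkoxybenzyne with a β-silyloxy ester, reasoned by extension from the CsF-promoted annulation of arynes with methyl salicylates to xanthones and from the fluoride-promoted O-arylation of alcohols by arynes, neither of which has been shown for an aliphatic β-oxido ester. Fluoride attacks the aryl silicon of 12 and triflate leaves to give 14, while fluoride (and later methoxide) removes the trimethylsilyl group of 13 and frees the alkoxide in a medium that holds no O–H proton. The alkoxide should add to C8a of 14, the aryne carbon remote from the C5 acetal oxygen, because that oxygen distorts the aryne and the negative charge is best placed at C4a beside it; this is what secures the regiochemistry. The C4a anion then attacks the ester carbonyl through a six-membered transition state (6-exo-trig acyl substitution), which forms C4–C4a and closes ring C faster than an external proton or silicon electrophile can arrive. The expelled methoxide is silylated at once by 13 or by Me3SiF and ends as MeOSiMe3, so this silyl transfer carries the chain and no alkoxide base is left to enolise 15. No stereocentre is created: C2 comes from 6 with its C–O bond intact and should stay (S), provided retro-aldol cleavage of the alkoxide and E1cB opening of 15 are suppressed, which the low standing concentration of alkoxide, the aprotic medium, the use of 12 as limiting reagent and the cold buffered quench are meant to ensure.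

Step 8
Reactants: 15 (2S)-5,7-bis(methoxymethoxy)-4'-O-geranylflavanone
Product: 16 (2S)-4'-O-geranylnaringenin [(2S)-5,7-dihydroxy-2-[4-(geranyloxy)phenyl]chroman-4-one]
Conditions: methanolic HCl (0.5 M), MeOH/THF, 20 °C, monitored
Reagents that add atoms: none
Why: Acid-catalysed transacetalisation: protonation of the acetal and loss of the phenol gives a methoxymethyl cation that methanol traps; the O5 acetal goes first, helped by hydrogen bonding of the freed phenol to the C4 carbonyl, and the O7 acetal follows. Dilute acid at room temperature should spare the allylic ether and the alkenes and should not open ring C, whose chalcone equilibrium is driven chiefly by base, so C2 should keep its configuration.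

## Compound list

1 | 4-hydroxyacetophenone | CC(=O)c1ccc(O)cc1 | starting material
2 | geranyl bromide, (2E)-1-bromo-3,7-dimethylocta-2,6-diene | CC(C)=CCC/C(C)=C/CBr | starting material
3 | 1-[4-(geranyloxy)phenyl]ethanone | CC(C)=CCC/C(C)=C/COc1ccc(C(C)=O)cc1 | intermediate
4 | dimethyl carbonate | COC(=O)OC | starting material
5 | methyl 3-[4-(geranyloxy)phenyl]-3-oxopropanoate | CC(C)=CCC/C(C)=C/COc1ccc(C(=O)CC(=O)OC)cc1 | intermediate
6 | methyl (3S)-3-hydroxy-3-[4-(geranyloxy)phenyl]propanoate | CC(C)=CCC/C(C)=C/COc1ccc([C@@H](O)CC(=O)OC)cc1 | intermediate
7 | phloroglucinol | Oc1cc(O)cc(O)c1 | starting material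
8 | 3,5-bis(methoxymethoxy)phenol | COCOc1cc(O)cc(OCOC)c1 | intermediate
9 | 2-bromo-3,5-bis(methoxymethoxy)phenol | COCOc1cc(O)c(Br)c(OCOC)c1 | intermediate
10 | [2-bromo-3,5-bis(methoxymethoxy)phenoxy]trimethylsilane | COCOc1cc(O[Si](C)(C)C)c(Br)c(OCOC)c1 | intermediate
11 | lithium 3,5-bis(methoxymethoxy)-2-(trimethylsilyl)phenoxide | COCOc1cc([O-])c([Si](C)(C)C)c(OCOC)c1.[Li+] | intermediate
12 | 3,5-bis(methoxymethoxy)-2-(trimethylsilyl)phenyl trifluoromethanesulfonate | COCOc1cc(OCOC)c([Si](C)(C)C)c(OS(=O)(=O)C(F)(F)F)c1 | intermediate
13 | methyl (3S)-3-[4-(geranyloxy)phenyl]-3-(trimethylsilyloxy)propanoate | CC(C)=CCC/C(C)=C/COc1ccc([C@@H](O[Si](C)(C)C)CC(=O)OC)cc1 | intermediate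
14 | 3,5-bis(methoxymethoxy)benzyne | COCOC1=CC(OCOC)=CC#C1 | intermediate
15 | (2S)-5,7-bis(methoxymethoxy)-4'-O-geranylflavanone | CC(C)=CCC/C(C)=C/COc1ccc([C@@H]2CC(=O)c3c(OCOC)cc(OCOC)cc3O2)cc1 | intermediate
16 | (2S)-4'-O-geranylnaringenin | CC(C)=CCC/C(C)=C/COc1ccc([C@@H]2CC(=O)c3c(O)cc(O)cc3O2)cc1 | target

## Step count and least certain steps

Total step count: 8. Longest linear sequence: 5 steps (7 → 8 → 9 → 12 → 15 → 16; the branch 1 → 3 → 5 → 6 → 15 → 16 is equally long).

**Step 7 (key step).** Four processes may spoil it:
- retro-aldol fragmentation of the alkoxide before it meets 14, which would also racemise whatever recombines;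
- capture of the C4a anion by a proton (from C3–H or adventitious moisture) or by a silicon electrophile instead of the ester, which stops at the uncyclised aryl ether;
- enolisation of 15 by residual base with E1cB opening of ring C and loss of configuration;
- ene reaction of 14 with the geranyl alkenes.

Fallback by known reaction types, setting out from 5 and 9 and returning at 15. 5 is reduced as in step 3 but with RuCl[(R,R)-TsDPEN](p-cymene) to methyl (3R)-3-hydroxy-3-[4-(geranyloxy)phenyl]propanoate F1. Mitsunobu etherification of F1 with 9 (PPh3, DIAD, toluene, 0 °C) inverts the carbinol and should give methyl (3S)-3-[2-bromo-3,5-bis(methoxymethoxy)phenoxy]-3-[4-(geranyloxy)phenyl]propanoate F2. Bromine–lithium exchange (t-BuLi, THF, −100 °C) followed by Parham cyclisation of the aryllithium onto the ester, with an acetic acid quench at low temperature, closes ring C to 15. This forms O1–C2 and C4–C4a in separate steps; its own weak points are elimination or partial ionisation at the electron-rich benzylic carbon during the Mitsunobu reaction and β-elimination of the aryloxide during the cyclisation.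

**Step 3.** Reduction may be slow and the enantioselectivity eroded, because the ketone is deactivated by the para-alkoxy group and partly enolised; formylation of the electron-rich benzylic alcohol is also possible.

Fallback by a C–C bond-forming route to the stereocentre, setting out from 2 and returning at 13. 4-Hydroxybenzaldehyde is alkylated with 2 (K2CO3, acetone) to 4-(geranyloxy)benzaldehyde F3. A catalytic asymmetric Mukaiyama acetate aldol with 1-methoxy-1-(trimethylsilyloxy)ethene should then give 13 directly by silyl transfer. The catalyst would be Ti(OiPr)4 with the tridentate Schiff-base ligand from 2-amino-2'-hydroxy-1,1'-binaphthyl and 3-bromo-5-tert-butylsalicylaldehyde plus 3,5-di-tert-butylsalicylic acid, in Et2O at −10 °C. The ligand enantiomer that directs attack to the Si face of the aldehyde is the one needed. A desilylated sample gives 6 for assay.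

**Step 5.** Bromination may occur at the para position between the two acetal groups, or a second bromination may follow, since all three free ring positions are strongly activated.

Fallback by coordination-directed metalation instead of electrophilic substitution, setting out from 8 and returning at 12. 8 is acylated (ClC(O)NEt2, K2CO3, MeCN) to 3,5-bis(methoxymethoxy)phenyl N,N-diethylcarbamate F4. Lithiation with s-BuLi/TMEDA in THF at −78 °C should occur between the carbamate, the stronger director, and an acetal; quenching with Me3SiCl gives 3,5-bis(methoxymethoxy)-2-(trimethylsilyl)phenyl N,N-diethylcarbamate F5. Reductive removal of the carbamate with Cp2Zr(H)Cl (THF, 20 °C) gives 3,5-bis(methoxymethoxy)-2-(trimethylsilyl)phenol F6. Triflation (NaH, PhNTf2, THF) gives 12.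

**Step 8.** Acid may ionise the allylic aryl ether (loss of the geranyl group) or add methanol or HCl to the trisubstituted alkenes before the slower O7 acetal has been cleaved.

Fallback by aprotic silyl exchange instead of protic solvolysis, setting out from 15 and returning at 16. Me3SiOTf with 2,2'-bipyridyl in MeCN at 0 °C should exchange both methoxymethyl groups for trimethylsilyl groups under buffered, non-protic conditions, giving (2S)-4'-O-geranyl-5,7-bis(trimethylsilyloxy)flavanone F7. Its aryl silyl ethers are hydrolysed by water on work-up to 16.

## Further compounds

F1 | step 7 | methyl (3R)-3-hydroxy-3-[4-(geranyloxy)phenyl]propanoate | CC(C)=CCC/C(C)=C/COc1ccc([C@H](O)CC(=O)OC)cc1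
F2 | step 7 | methyl (3S)-3-[2-bromo-3,5-bis(methoxymethoxy)phenoxy]-3-[4-(geranyloxy)phenyl]propanoate | CC(C)=CCC/C(C)=C/COc1ccc([C@@H](Oc2cc(OCOC)cc(OCOC)c2Br)CC(=O)OC)cc1
F3 | step 3 | 4-(geranyloxy)benzaldehyde | CC(C)=CCC/C(C)=C/COc1ccc(C=O)cc1
F4 | step 5 | 3,5-bis(methoxymethoxy)phenyl N,N-diethylcarbamate | CCN(CC)C(=O)Oc1cc(OCOC)cc(OCOC)c1
F5 | step 5 | 3,5-bis(methoxymethoxy)-2-(trimethylsilyl)phenyl N,N-diethylcarbamate | CCN(CC)C(=O)Oc1cc(OCOC)cc(OCOC)c1[Si](C)(C)C
F6 | step 5 | 3,5-bis(methoxymethoxy)-2-(trimethylsilyl)phenol | COCOc1cc(O)c([Si](C)(C)C)c(OCOC)c1
F7 | step 8 | (2S)-4'-O-geranyl-5,7-bis(trimethylsilyloxy)flavanone | CC(C)=CCC/C(C)=C/COc1ccc([C@@H]2CC(=O)c3c(O[Si](C)(C)C)cc(O[Si](C)(C)C)cc3O2)cc1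
A1 | alternative 1 | 5,7-bis(tert-butyldimethylsilyloxy)-2,2-dimethyl-4H-1,3-benzodioxin-4-one | CC1(C)OC(=O)c2c(O[Si](C)(C)C(C)(C)C)cc(O[Si](C)(C)C(C)(C)C)cc2O1
A2 | alternative 1 | 3,5-bis(tert-butyldimethylsilyloxy)-6-(oxomethylidene)cyclohexa-2,4-dien-1-one | O=C=C1C(=O)C=C(O[Si](C)(C)C(C)(C)C)C=C1O[Si](C)(C)C(C)(C)C
A3 | alternative 1 | 4-(geranyloxy)styrene | CC(C)=CCC/C(C)=C/COc1ccc(C=C)cc1
A4 | alternative 1 | (2S)-5,7-bis(tert-butyldimethylsilyloxy)-4'-O-geranylflavanone | CC(C)=CCC/C(C)=C/COc1ccc([C@@H]2CC(=O)c3c(O[Si](C)(C)C(C)(C)C)cc(O[Si](C)(C)C(C)(C)C)cc3O2)cc1
A5 | alternative 2 | (2S)-6-(diazoacetyl)-2-[4-(geranyloxy)phenyl]-2,3-dihydro-4H-pyran-4-one | CC(C)=CCC/C(C)=C/COc1ccc([C@@H]2CC(=O)C=C(C(=O)C=[N+]=[N-])O2)cc1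
A6 | alternative 2 | (2S)-2-[4-(geranyloxy)phenyl]-6-(2-oxoethenyl)-2,3-dihydro-4H-pyran-4-one | CC(C)=CCC/C(C)=C/COc1ccc([C@@H]2CC(=O)C=C(C=C=O)O2)cc1
A7 | alternative 2 | (triisopropylsilyloxy)ethyne | C#CO[Si](C(C)C)(C(C)C)C(C)C
A8 | alternative 2 | (2S)-5-hydroxy-7-(triisopropylsilyloxy)-4'-O-geranylflavanone | CC(C)=CCC/C(C)=C/COc1ccc([C@@H]2CC(=O)c3c(O)cc(O[Si](C(C)C)(C(C)C)C(C)C)cc3O2)cc1
A9 | alternative 3 | (1R,3S)-1-[2-bromo-4,6-bis(methoxymethoxy)phenyl]-3-[4-(geranyloxy)phenyl]propane-1,3-diol | CC(C)=CCC/C(C)=C/COc1ccc([C@@H](O)C[C@@H](O)c2c(OCOC)cc(OCOC)cc2Br)cc1
A10 | alternative 3 | (2S,4R)-5,7-bis(methoxymethoxy)-4'-O-geranylflavan-4-ol | CC(C)=CCC/C(C)=C/COc1ccc([C@@H]2C[C@@H](O)c3c(OCOC)cc(OCOC)cc3O2)cc1
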